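**Plan**

- Retrosynthesis: cut C12–C13 (butenolide, sp3–sp2 coupling), C9–C11 (vinyl on a C9 enol triflate), C4–C18 and C4–C19 (methyl cuprate and an alkoxymethyl anion on a ring A enone), then both C5–C6 and C8–C9 of ring B at once. This leaves (S)-3-methyl-3-(nitromethyl)cyclohexanone and crotonaldehyde.
- Enabling feature: in ring B the carbinol C6 and the olefinic C8 are 1,3 across C7, so C6–C7–C8(–C17) is crotonaldehyde, while C5 and C9 both flank the quaternary C10. With C4 as a ketone and C9 as a nitro carbon, these two are the nucleophiles of a [3+3] Michael/aldol annulation.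
- Forward: ring A (with C10) first, ring B by the annulation, then C9 nitro → ketone → enol triflate → 8(9),11-diene. The ring A ketone is taken to the transposed enone, the C4 quaternary centre and the C2 carbinol; the butenolide is coupled last and two protecting groups are removed.
- Stereochemistry: C10 from the amine-catalysed nitromethane addition; C5 and C6 from the reversible aldol (trans fusion, equatorial 6α-OH); C4 from cuprate attack anti to the C10 methyl; C2 from an equilibrating reduction.

Key step: step 2

Remark: positions follow labdane numbering (C1–C10 decalin, C11–C16 side chain, C17 on C8, C18/C19 on C4, C20 on C10) and α is the face opposite the C10 methyl; compounds 5–8 are drawn as the expected 8α,9β epimer, and any other C8/C9 epimer converges at 9 and 11.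

**Step 1**
Reactants: 1 3-methylcyclohex-2-en-1-one; 2 nitromethane
Product: 3 (S)-3-methyl-3-(nitromethyl)cyclohexan-1-one
Conditions: 9-amino-9-deoxy-epi-cinchona primary amine (the quinine- or quinidine-derived antipode that gives S, 10 mol%), PhCO2H (20 mol%), MeNO2, 9 kbar, 50 °C
Reagents that add atoms: none
Why: Iminium-activated Michael addition of nitromethane to the β-methyl enone (organocatalytic conjugate addition, accelerated by pressure) forms the C10 quaternary centre, the chiral primary amine shielding one face of the iminium ion to give the (S)-ketone.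

**Step 2**
Reactants: 3 (S)-3-methyl-3-(nitromethyl)cyclohexan-1-one; 4 (E)-but-2-enal
Product: 6 trans-fused 6α-hydroxy-8α,10β-dimethyl-9β-nitrodecalin-4-one, via Michael adduct 5 (not isolated)
Conditions: (S)-α,α-diphenylprolinol trimethylsilyl ether (20 mol%), PhCO2H (20 mol%), 4 (2 equiv), MeOH, 0 °C → rt; then DBU (0.3 equiv), rt
Reagents that add atoms: none
Why: Iminium activation of crotonaldehyde lets the nitronate carbon C9 add to C8 (nitro-Michael), and the liberated aldehyde C6 is then attacked by the C5 enol(ate) of the C4 ketone (intramolecular aldol), so that C8–C9 and C5–C6 form in one flask and ring B closes as a formal [3+3] annulation. The closest known reaction type is the organocatalytic nitro-Michael/aldol domino of nitro ketones with enals. Ring B closes in the 6-(enolexo)-exo-trig mode; the C3 enolate could only reach an eight-membered ring, and attack of the aldehyde enamine on C4 would give a bridged tertiary aldol that reverts. C5 and C6 are set under thermodynamic control by the C10 centre: DBU keeps the aldol reversible and C5 and C9 epimerizable, so the trans-fused chair with equatorial, C4=O-hydrogen-bonded 6α-OH and equatorial nitro should accumulate (a 6β-OH would be 1,3-diaxial to the C10 methyl); C8 is set by the catalyst and is erased in step 6. The step needs 1,4- over 1,2-addition of the nitronate, secured by iminium activation, and aldol addition without dehydration, secured by the mild base at room temperature and by silylation in the next step.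

**Step 3**
Reactants: 6 trans-fused 6α-hydroxy-8α,10β-dimethyl-9β-nitrodecalin-4-one
Product: 7 6α-(tert-butyldimethylsilyloxy) ether of 6
Conditions: TBSOTf, 2,6-lutidine, CH2Cl2, −78 → 0 °C
Reagents that add atoms: tert-butyldimethylsilyl trifluoromethanesulfonate, CC(C)(C)[Si](C)(C)OS(=O)(=O)C(F)(F)F
Why: Silylation of the equatorial C6 hydroxyl with a silyl triflate and a hindered pyridine (silyl ether protection) blocks retro-aldol and β-elimination in the basic steps that follow and touches no stereocenter.

**Step 4**
Reactants: 7 6α-silyloxy nitro ketone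
Product: 9 6α-(tert-butyldimethylsilyloxy)-8α,10β-dimethyl-trans-decalin-4,9-dione, via sodium nitronate 8 (not isolated)
Conditions: NaOMe (1.05 equiv), MeOH–CH2Cl2, −78 °C; then O3, −78 °C; N2 purge
Reagents that add atoms: ozone, [O-][O+]=O
Why: Oxidative Nef reaction: the nitro α-proton, far more acidic than any ketone α-proton, is removed by one equivalent of methoxide and ozone cleaves the nitronate C=N to the C9 ketone, after which the C8 methyl can settle equatorial.

**Step 5**
Reactants: 9 4,9-dione
Product: 10 4-(triethylsilyloxy)-3-ene enol silane of 9 (C9 ketone intact)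
Conditions: LiN(i-Pr)2 (1.05 equiv), Et3SiCl, THF, −78 °C
Reagents that add atoms: chlorotriethylsilane, CC[Si](Cl)(CC)CC
Why: Kinetic deprotonation by the hindered amide at the only unhindered α-methylene (C3; C5–H and C8–H are hindered methines) with in situ O-silylation (regioselective silyl enol ether formation) masks the C4 ketone and fixes the position of the later enone.

**Step 6**
Reactants: 10 enol silane ketone
Product: 11 C8=C9 enol triflate (9-trifluoromethanesulfonyloxy-3,8-diene)
Conditions: KN(SiMe3)2, PhNTf2, THF, −78 → 0 °C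
Reagents that add atoms: N-phenylbis(trifluoromethanesulfonimide), O=S(=O)(N(c1ccccc1)S(=O)(=O)C(F)(F)F)C(F)(F)F
Why: The C9 ketone can enolize only toward C8 because C10 is quaternary, so O-triflation of its potassium enolate (enol triflate formation) gives the tetrasubstituted C8=C9 enol triflate regiospecifically and removes the C8 stereocenter.

**Step 7**
Reactants: 11 enol triflate
Product: 12 9-vinyl-3,8-diene (C8=C9–C11=C12 diene, enol silane retained)
Conditions: Bu3SnCH=CH2, Pd(PPh3)4 (5 mol%), LiCl, THF, reflux
Reagents that add atoms: tributyl(vinyl)stannane, C=C[Sn](CCCC)(CCCC)CCCC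
Why: Stille cross-coupling of the hindered enol triflate with the vinylstannane (chloride-promoted, zerovalent palladium) attaches C11–C12 as a vinyl group under neutral conditions that leave the enol silane and the silyl ether intact.

**Step 8**
Reactants: 12 triene enol silane
Product: 13 9-vinyl-2,8-dien-4-one
Conditions: Pd(OAc)2 (1.1 equiv), MeCN, rt
Reagents that add atoms: none
Why: Saegusa–Ito oxidation: the enol silane gives a C3 palladium enolate and β-hydride loss from C2 delivers the C2=C3 enone conjugated to C4=O, the double-bond position being dictated by the enol silane.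

**Step 9**
Reactants: 13 dienone
Product: 14 tertiary allylic alcohol 4-hydroxy-4-[(methoxymethoxy)methyl]-9-vinyl-2,8-diene (C4 epimers)
Conditions: Bu3SnCH2OCH2OCH3, n-BuLi, THF, −78 °C; then 13, −78 °C; H2O
Reagents that add atoms: (methoxymethoxy)methyllithium, [Li]COCOC, made in the flask from tributyl[(methoxymethoxy)methyl]stannane, CCCC[Sn](CCCC)(CCCC)COCOC
Why: Tin–lithium exchange gives a small α-alkoxy organolithium whose 1,2-addition to the enone carbonyl at −78 °C (organolithium carbonyl addition) installs C19 as its MOM ether; the new C4 carbinol centre becomes sp2 in step 10, so its configuration is immaterial.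

**Step 10**
Reactants: 14 tertiary allylic alcohol
Product: 15 4-[(methoxymethoxy)methyl]-9-vinyl-3,8-dien-2-one
Conditions: pyridinium chlorochromate (C5H5NH[CrO3Cl], 3 equiv), 4 Å molecular sieves, CH2Cl2, rt
Reagents that add atoms: pyridinium chlorochromate, [O-][Cr](=O)(=O)Cl.c1cc[nH+]cc1
Why: Babler–Dauben oxidative transposition: the tertiary allylic chromate ester shifts [3,3] to C2 and is oxidized there, giving the C2 ketone with the alkoxymethyl-bearing C4 as the enone β-carbon.

**Step 11**
Reactants: 15 transposed enone
Product: 16 4α-methyl-4β-[(methoxymethoxy)methyl]-9-vinyl-8-en-2-one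
Conditions: MeLi (2 equiv), CuI (gives Me2CuLi), BF3·OEt2, Et2O, −78 → −30 °C; then H2O
Reagents that add atoms: lithium dimethylcuprate, [Li+].C[Cu-]C
Why: Lewis acid-assisted conjugate addition of the methylcuprate to the β,β-disubstituted enone creates the C4 quaternary centre; the β-face is blocked by the syn-axial C10 methyl, so methyl should enter from the α-face and leave CH2OMOM axial (β) as required.

**Step 12**
Reactants: 16 2-ketone
Product: 17 2α-alcohol (6-O-TBS, 19-O-MOM, 8(9),11-diene)
Conditions: Al(Oi-Pr)3, i-PrOH (trace acetone), toluene, reflux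
Reagents that add atoms: none
Why: Meerwein–Ponndorf–Verley reduction is reversible, so the C2 carbinol should equilibrate to the equatorial 2α-alcohol, the axial epimer being destabilized by syn-axial contacts with the C10 methyl and the C4 CH2OMOM group.

**Step 13**
Reactants: 17 2α-alcohol diene; 18 4-bromofuran-2(5H)-one
Product: 20 6-O-TBS-19-O-MOM-protected target, via B-alkyl-9-BBN borane 19 (not isolated)
Conditions: 9-BBN (2.5 equiv), THF, rt; then 18, Pd(dppf)Cl2 (5 mol%), AsPh3, K3PO4 (aq), DMF–THF, rt
Reagents that add atoms: none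
Why: 9-BBN hydroborates only the monosubstituted C11=C12 end of the diene (boron at C12), and B-alkyl Suzuki–Miyaura coupling with the β-bromobutenolide forms C12–C13, delivering the intact butenolide without touching the tetrasubstituted C8=C9 bond.

**Step 14**
Reactants: 20 protected target
Product: 21 2α,6α,19-trihydroxylabda-8,13-dien-15,16-olide (target)
Conditions: HCl (2 M aq), MeOH–THF, 45 °C
Reagents that add atoms: none
Why: Acid hydrolysis cleaves the MOM acetal and the silyl ether in one operation (global deprotection) without affecting the butenolide, the tetrasubstituted alkene or any stereocenter.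

**Compound list**

1 | 3-methylcyclohex-2-en-1-one | CC1=CC(=O)CCC1 | starting material
2 | nitromethane | C[N+](=O)[O-] | starting material
3 | (S)-3-methyl-3-(nitromethyl)cyclohexan-1-one | [O-][N+](=O)C[C@@]1(C)CCCC(=O)C1 | intermediate
4 | (E)-but-2-enal (crotonaldehyde) | C/C=C/C=O | starting material
5 | 3-methyl-4-[(1S)-1-methyl-3-oxocyclohexyl]-4-nitrobutanal (Michael adduct, 8α,9β as drawn) | C[C@H](CC=O)[C@H]([N+](=O)[O-])[C@@]1(C)CCCC(=O)C1 | intermediate
6 | 8-hydroxy-4a,6-dimethyl-5-nitrooctahydronaphthalen-1(2H)-one; labdane positions 4-oxo, 5α-H, 6α-OH, 8α-CH3, 9β-NO2, 10β-CH3 | C[C@H]1[C@H]([N+](=O)[O-])[C@@]2(C)CCCC(=O)[C@@H]2[C@@H](O)C1 | intermediate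
7 | 6α-O-tert-butyldimethylsilyl ether of 6 | C[C@H]1[C@H]([N+](=O)[O-])[C@@]2(C)CCCC(=O)[C@@H]2[C@@H](O[Si](C)(C)C(C)(C)C)C1 | intermediate
8 | sodium C9 nitronate of 7 | C[C@H]1C(=[N+]([O-])[O-])[C@@]2(C)CCCC(=O)[C@@H]2[C@@H](O[Si](C)(C)C(C)(C)C)C1.[Na+] | intermediate
9 | 6α-(tert-butyldimethylsilyloxy)-8α,10β-dimethyl-trans-decalin-4,9-dione | C[C@H]1C(=O)[C@@]2(C)CCCC(=O)[C@@H]2[C@@H](O[Si](C)(C)C(C)(C)C)C1 | intermediate
10 | C3=C4 triethylsilyl enol ether of 9 (C9 ketone retained) | C[C@H]1C(=O)[C@@]2(C)CCC=C(O[Si](CC)(CC)CC)[C@@H]2[C@@H](O[Si](C)(C)C(C)(C)C)C1 | intermediate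
11 | C8=C9 enol triflate of 10 | CC1=C(OS(=O)(=O)C(F)(F)F)[C@@]2(C)CCC=C(O[Si](CC)(CC)CC)[C@@H]2[C@@H](O[Si](C)(C)C(C)(C)C)C1 | intermediate
12 | 9-vinyl-3,8-diene bearing the C4 triethylsilyl enol ether and the 6α-silyl ether | CC1=C(C=C)[C@@]2(C)CCC=C(O[Si](CC)(CC)CC)[C@@H]2[C@@H](O[Si](C)(C)C(C)(C)C)C1 | intermediate
13 | 6α-(tert-butyldimethylsilyloxy)-8,10β-dimethyl-9-vinyl-2,8-dien-4-one (5α-H) | CC1=C(C=C)[C@@]2(C)CC=CC(=O)[C@@H]2[C@@H](O[Si](C)(C)C(C)(C)C)C1 | intermediate
14 | 4-hydroxy-4-[(methoxymethoxy)methyl] adduct of 13 (C4 epimers, not separated) | CC1=C(C=C)[C@@]2(C)CC=CC(O)(COCOC)[C@@H]2[C@@H](O[Si](C)(C)C(C)(C)C)C1 | intermediate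
15 | 6α-(tert-butyldimethylsilyloxy)-4-[(methoxymethoxy)methyl]-8,10β-dimethyl-9-vinyl-3,8-dien-2-one | CC1=C(C=C)[C@@]2(C)CC(=O)C=C(COCOC)[C@@H]2[C@@H](O[Si](C)(C)C(C)(C)C)C1 | intermediate
16 | 4α-methyl-4β-[(methoxymethoxy)methyl]-6α-(tert-butyldimethylsilyloxy)-8,10β-dimethyl-9-vinyl-8-en-2-one | CC1=C(C=C)[C@@]2(C)CC(=O)C[C@](C)(COCOC)[C@@H]2[C@@H](O[Si](C)(C)C(C)(C)C)C1 | intermediate
17 | 2α-alcohol from 16 | CC1=C(C=C)[C@@]2(C)C[C@@H](O)C[C@](C)(COCOC)[C@@H]2[C@@H](O[Si](C)(C)C(C)(C)C)C1 | intermediate
18 | 4-bromofuran-2(5H)-one | BrC1=CC(=O)OC1 | starting material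
19 | C12 B-alkyl-9-borabicyclo[3.3.1]nonane from 17 | CC1=C(CCB2C3CCCC2CCC3)[C@@]4(C)C[C@@H](O)C[C@](C)(COCOC)[C@@H]4[C@@H](O[Si](C)(C)C(C)(C)C)C1 | intermediate
20 | 6-O-tert-butyldimethylsilyl-19-O-methoxymethyl derivative of the target | CC1=C(CCC2=CC(=O)OC2)[C@@]3(C)C[C@@H](O)C[C@](C)(COCOC)[C@@H]3[C@@H](O[Si](C)(C)C(C)(C)C)C1 | intermediate
21 | 2α,6α,19-trihydroxylabda-8,13-dien-15,16-olide | CC1=C(CCC2=CC(=O)OC2)[C@@]2(C)C[C@@H](O)C[C@](C)(CO)[C@@H]2[C@@H](O)C1 | target

**Step count and risks**

Total steps: 14. Longest linear sequence: 14 steps (1 → 21); compounds 2, 4, 18 and the reagents are commercial.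

Steps most likely to fail:

1. Step 2. The hindered neopentyl nitronate may add slowly to the iminium ion, and the keto aldehyde may be diverted by aldehyde-enamine aldol onto C4 or lose water after ring closure. The fallback decouples the two bond formations with an ester-level acceptor. Setting out from 3, ketalization (ethylene glycol, TsOH, benzene, reflux) should give (7S)-7-methyl-7-(nitromethyl)-1,4-dioxaspiro[4.5]decane F1. DBU-mediated nitro-Michael addition of F1 to methyl (E)-but-2-enoate in MeCN should give the nitro ester ketal F2, and i-Bu2AlH at −78 °C the aldehyde ketal F3. Aqueous HCl in THF then unmasks the ketone (giving 5) and K2CO3 in MeOH closes ring B, returning to the route at 6.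

2. Step 11. Methyl transfer to the β,β-disubstituted C4, which is flanked by the ring-fusion carbon and peri to the C6 silyl ether, may be slow, may lose face selectivity or may give 1,2-addition. The fallback sets out from 15 and uses Corey–Chaykovsky cyclopropanation (Me3S(O)I, NaH, DMSO), in which the small sulfoxonium ylide should add from the α-face to give the 3α,4α-methano ketone F4. SmI2 (THF–HMPA, t-BuOH) should then cleave the cyclopropane bond between C3 and the methylene, the one aligned with the ketyl, turning the methylene into the 4α-methyl group and returning to the route at 16.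

3. Step 10. The chromate-mediated transposition may over-oxidize the electron-rich diene or strip the acid-labile MOM acetal. The fallback sets out from 14 and separates isomerization from oxidation: catalytic Ph3SiOReO3 in Et2O at 0 °C should effect the 1,3-transposition to the secondary allylic alcohol F5 (C2 carbinol, trisubstituted C3=C4 alkene), and Dess–Martin periodinane should then oxidize it, returning to the route at 15.

**Further compounds**

F1 | step 2 | (7S)-7-methyl-7-(nitromethyl)-1,4-dioxaspiro[4.5]decane | [O-][N+](=O)C[C@@]1(C)CCCC2(C1)OCCO2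
F2 | step 2 | methyl 3-methyl-4-[(7S)-7-methyl-1,4-dioxaspiro[4.5]decan-7-yl]-4-nitrobutanoate (C3/C4 epimers) | COC(=O)CC(C)C([N+](=O)[O-])[C@@]1(C)CCCC2(C1)OCCO2
F3 | step 2 | 3-methyl-4-[(7S)-7-methyl-1,4-dioxaspiro[4.5]decan-7-yl]-4-nitrobutanal (C3/C4 epimers) | O=CCC(C)C([N+](=O)[O-])[C@@]1(C)CCCC2(C1)OCCO2
F4 | step 11 | 3α,4α-methano-4β-[(methoxymethoxy)methyl]-6α-(tert-butyldimethylsilyloxy)-8,10β-dimethyl-9-vinyl-8-en-2-one | CC1=C(C=C)[C@@]2(C)CC(=O)[C@H]3C[C@@]3(COCOC)[C@@H]2[C@@H](O[Si](C)(C)C(C)(C)C)C1
F5 | step 10 | 2-hydroxy-4-[(methoxymethoxy)methyl]-6α-(tert-butyldimethylsilyloxy)-8,10β-dimethyl-9-vinyl-3,8-diene (C2 epimers) | CC1=C(C=C)[C@@]2(C)CC(O)C=C(COCOC)[C@@H]2[C@@H](O[Si](C)(C)C(C)(C)C)C1
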